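The trans-decalin and its C8 oxygen are traced back to one acyclic chain: a farnesylacetone-derived epoxy dienone. A single Lewis-acid cascade, started at a (13S,14S)-epoxide and ended by the ketone oxygen, forms C4–C5, C9–C10 and C8–O, closes rings A and B plus a temporary oxygen ring C, and sets C4, C5, C8, C9 and C10. It exploits the chair–chair fold of a farnesyl chain onto C1–C10, the 8α-oxygen as a captured C8 cation, and equatorial C18 as the (E)-silyloxymethyl group of the epoxide. The precursor is a free methyl ketone with two (E)-trisubstituted alkenes and a TBS-protected hydroxymethyl epoxide. O18 later carries oxidation to C6; the dienyl butenolide is attached last.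

Key step: step 6

Remark on the chemistry: the 6α-hydroxy-18-aldehyde of the target can close reversibly to its 18,6α-lactol, so 19 and 23 are written in the open form of the target; phosphonate 16 is taken as a commercial reagent.

Numbering: acyclic compounds are numbered as pentadecan-2-ones (C2 ketone, C13/C14 epoxide). Cyclic compounds use labdane numbering: decalin C1–C10, chain C11–C13 from C9, C16 the methyl on C13, C17 on C8, C18 (α, equatorial) and C19 (β) on C4, C20 on C10. "14,15-Dinorlabdane" is this C18 skeleton.

Step 1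
Reactants: 1 (2E,6E)-farnesol
Product: 2 (2E,6E)-farnesyl bromide
Conditions: PBr3 (0.4 equiv), Et2O, −10 °C
Reagents that add atoms: phosphorus tribromide, BrP(Br)Br
Why: SN2 bromination of a primary allylic alcohol through its phosphite ester, which at low temperature should keep the 2E geometry and avoid allylic transposition.

Step 2
Reactants: 2 (2E,6E)-farnesyl bromide; 3 ethyl acetoacetate
Product: 5 (5E,9E)-6,10,14-trimethylpentadeca-5,9,13-trien-2-one (farnesylacetone), via farnesylated keto ester 4 (not isolated)
Conditions: NaOEt, EtOH, 0 °C → rt; then aq. NaOH, 60 °C; then aq. HCl to pH 4, 50 °C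
Reagents that add atoms: none
Why: acetoacetic ester synthesis, in which the stabilised enolate is C-alkylated at the primary allylic carbon (SN2, alkenes untouched) and the β-keto acid formed on saponification loses CO2.

Step 3
Reactants: 5 farnesylacetone
Product: 6 (5E,9E,13E)-15-hydroxy-6,10,14-trimethylpentadeca-5,9,13-trien-2-one
Conditions: SeO2 (0.3 equiv), t-BuOOH (3 equiv), salicylic acid (0.1 equiv), CH2Cl2, 0 °C → rt, stopped at partial conversion
Reagents that add atoms: tert-butyl hydroperoxide, CC(C)(C)OO
Why: catalytic SeO2 allylic oxidation (ene reaction then [2,3]-shift) is selective for the (E)-methyl of the terminal isopropylidene group; the ketone is left unprotected, which rules out a borohydride work-up, so the run is stopped early and 5 is recovered.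

Step 4
Reactants: 6 the (13E)-allylic alcohol
Product: 7 (5E,9E,13S,14S)-13,14-epoxy-15-hydroxy-6,10,14-trimethylpentadeca-5,9-dien-2-one
Conditions: Ti(OiPr)4 (10 mol%), L-(+)-diethyl tartrate (12 mol%), t-BuOOH (2 equiv, in decane), 4 Å MS, CH2Cl2, −20 °C
Reagents that add atoms: tert-butyl hydroperoxide, CC(C)(C)OO
Why: Katsuki–Sharpless asymmetric epoxidation, which touches only the allylic alkene and with the L-(+)-tartrate should give the (S,S)-epoxide as it does for other (E)-2-methylalk-2-en-1-ols, setting C13 and C14 (the future C3 and C4).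

Step 5
Reactants: 7 the epoxy alcohol
Product: 8 (5E,9E,13S,14S)-15-(tert-butyldimethylsilyloxy)-13,14-epoxy-6,10,14-trimethylpentadeca-5,9-dien-2-one
Conditions: TBSCl, imidazole, DMF, 0 °C → rt
Reagents that add atoms: tert-butyldimethylsilyl chloride, CC(C)(C)[Si](C)(C)Cl
Why: standard silylation of a primary alcohol under basic conditions that leave the epoxide and ketone alone; the ketone was never masked, so no acid step is needed before the cyclisation.

Step 6
Reactants: 8 the epoxy dienone
Product: 9 18-(tert-butyldimethylsilyloxy)-8α,13-epoxy-14,15-dinorlabd-12-en-3β-ol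
Conditions: MeAlCl2 (2.2 equiv), CH2Cl2, −78 °C; then Et3N, −78 °C → rt; aq. NaHCO3
Reagents that add atoms: none
Why: MeAlCl2 binds the epoxide oxygen (a second equivalent is held by the ketone) and the tertiary C4–O bond ionises as C5 of the (E)-5,10-alkene attacks anti, closing ring A (six-membered, endo mode, tertiary C10 cation); C9 of the (E)-8,9-alkene then adds to C10 to close ring B in the same endo mode through a chair–chair fold, the C13 carbonyl oxygen captures the tertiary C8 cation anti to the new C9–C10 bond to close ring C (six-membered, carbonyl bond inside the ring), and loss of H12 on the amine quench gives the enol ether. The closest known reactions are Lewis-acid epoxy-polyene cyclisations of oxidosqualene-type substrates and the acid cyclisation of farnesylacetone to the tricyclic enol ether sclareol oxide. C3 comes unchanged from the (13S) epoxide carbon and, by requiring an equatorial C3–O bond in the chair, selects the face of the 5,10-alkene; C4 is set by inversion at the epoxide carbon, so the (E)-silyloxymethyl group becomes equatorial C18. C5 and C10 are set by anti addition across the (E)-5,10-alkene (trans ring fusion), C9 by the (E)-8,9-alkene in the chair (H9 α, chain β), and C8 by anti capture (oxygen α and equatorial, methyl β and axial). The step needs cleavage of the tertiary and not the secondary epoxide C–O bond, which the trisubstituted epoxide and the six-membered endo path favour despite the inductive pull of the CH2OTBS group. It also needs oxygen capture in place of early proton loss, which the all-tertiary cation sequence and the ketone oxygen five atoms from C8 favour.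

Step 7
Reactants: 9 the tricyclic enol ether alcohol
Product: 10 O-[18-(tert-butyldimethylsilyloxy)-8α,13-epoxy-14,15-dinorlabd-12-en-3β-yl] 1H-imidazole-1-carbothioate
Conditions: 1,1'-thiocarbonyldiimidazole (2 equiv), DMAP (0.2 equiv), ClCH2CH2Cl, 80 °C
Reagents that add atoms: 1,1'-thiocarbonyldiimidazole, S=C(n1ccnc1)n1ccnc1
Why: thioacylation of the equatorial secondary alcohol (first half of the Barton–McCombie deoxygenation) under neutral conditions, which spare the enol ether and avoid the O3-to-O18 silyl shift that an alkoxide could start.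

Step 8
Reactants: 10 the thiocarbonylimidazolide
Product: 11 18-(tert-butyldimethylsilyloxy)-8α,13-epoxy-14,15-dinorlabd-12-ene
Conditions: Bu3SnH (2 equiv), AIBN (0.2 equiv), toluene, 110 °C
Reagents that add atoms: none
Why: Barton–McCombie radical deoxygenation, in which the stannyl radical adds to sulfur, the C3–O bond breaks and the secondary radical takes hydrogen from the stannane, so C3 becomes a methylene while enol ether and silyl ether stay inert.

Step 9
Reactants: 11 the deoxygenated enol ether
Product: 12 (13S)-13-methoxy-8α,13-epoxy-14,15-dinorlabdan-18-ol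
Conditions: p-TsOH·H2O (0.1 equiv), MeOH/CH2Cl2, rt; then Et3N
Reagents that add atoms: methanol, CO
Why: acid-catalysed addition of methanol to the enol ether through the C13 oxocarbenium ion masks ring C as a mixed ketal while the same acid methanolyses the primary silyl ether; the axial-methoxy (13S) epimer is expected (anomeric effect, C16 methyl kept away from the C17 methyl), and C13 is erased again in step 11.

Step 10
Reactants: 12 the ketal alcohol
Product: 13 (13S)-13-methoxy-6α,18:8α,13-diepoxy-14,15-dinorlabdane
Conditions: PhI(OAc)2 (1.5 equiv), I2 (1 equiv), NaHCO3, cyclohexane/CH2Cl2, visible light, 25 °C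
Reagents that add atoms: none
Why: hypoiodite (Suárez) remote functionalisation, in which the O18 alkoxyl radical on the equatorial C4 arm lies beside the equatorial 6α-hydrogen, so 1,5-hydrogen transfer, oxidation of the C6 radical and ring closure should give the tetrahydrofuran, with C6–O necessarily α because the bridge can only form on that face.

Step 11
Reactants: 13 the 6α,18-ether
Product: 15 8α-hydroxy-13-oxo-14,15-dinorlabdan-18,6α-olide, via ketal lactone 14 (not isolated)
Conditions: RuCl3·xH2O (5 mol%), NaIO4 (4 equiv), CCl4/MeCN/H2O, rt; then 1 M HCl, THF, rt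
Reagents that add atoms: sodium periodate, [Na+].[O-]I(=O)(=O)=O; water, O
Why: RuO4 oxidation of a cyclic ether to the lactone at the open C18 methylene (the remaining C6 hydrogen is axial and shielded by the C19 and C20 methyl groups), after which dilute aqueous acid hydrolyses the mixed ketal to the δ-hydroxy ketone without touching C6.

Step 12
Reactants: 15 the hydroxy keto lactone; 16 diethyl [3-(trimethylsilyl)prop-2-yn-1-yl]phosphonate
Product: 18 (13E)-8α-hydroxy-13-(prop-2-yn-1-ylidene)-14,15-dinorlabdan-18,6α-olide, via silylated enyne 17 (not isolated)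
Conditions: 16 (3 equiv), LiN(SiMe3)2 (3.2 equiv), THF, −78 °C → rt; then Bu4NF, 0 °C
Reagents that add atoms: none
Why: Horner–Wadsworth–Emmons olefination of the methyl ketone with the lithiated propargylic phosphonate should give mainly the (13E)-enyne (alkynyl group trans to the larger C12 arm), the minor (13Z) isomer being removed by chromatography, and fluoride then cleaves the C–Si bond; the lactone has no α-hydrogen and a shielded carbonyl, and the enyne cannot take up the C8 alkoxide.

Step 13
Reactants: 18 the enyne lactone
Product: 19 (13E)-6α,8α-dihydroxy-13-(prop-2-yn-1-ylidene)-14,15-dinorlabdan-18-al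
Conditions: i-Bu2AlH (2.5 equiv), CH2Cl2, −78 °C; MeOH, aq. Rochelle salt
Reagents that add atoms: none
Why: half-reduction of a γ-lactone, which at −78 °C should stop at the aluminium hemiacetal and release the lactol/hydroxy aldehyde on work-up, while the isolated enyne and the tertiary alkoxide are inert.

Step 14
Reactants: 20 but-2-ynoic acid
Product: 21 (Z)-3-iodobut-2-enoic acid
Conditions: NaI (1.6 equiv), AcOH, 115 °C
Reagents that add atoms: sodium iodide, [Na+].[I-]
Why: conjugate addition of iodide to the ynoic acid followed by anti protonation, the known route to (Z)-β-iodoalkenoic acids, which places iodine cis to the carboxyl group.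

Step 15
Reactants: 19 the hydroxy aldehyde enyne; 21 (Z)-3-iodobut-2-enoic acid
Product: 23 (13E)-13-{2-[(2Z)-3-methyl-5-oxofuran-2(5H)-ylidene]ethylidene}-6α,8α-dihydroxy-14,15-dinorlabdan-18-al (target CNP0278517.1), via dienynoic acid 22 (not isolated)
Conditions: Pd(PPh3)4 (5 mol%), CuI (10 mol%), Et3N (3 equiv), MeCN, rt, dark
Reagents that add atoms: none
Why: tandem Sonogashira coupling and 5-exo-dig lactonisation of a (Z)-β-iodo acid with a terminal alkyne, in which the carboxylate adds anti across the metal-activated triple bond to give the (Z)-ylidene butenolide; no Lewis acid or hydride meets the free C18 aldehyde and the hydroxyl groups, and the (13E) alkene is not touched.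

Compound list
1 | (2E,6E)-farnesol | CC(C)=CCC/C(C)=C/CC/C(C)=C/CO | starting material
2 | (2E,6E)-farnesyl bromide | CC(C)=CCC/C(C)=C/CC/C(C)=C/CBr | intermediate
3 | ethyl acetoacetate | CCOC(=O)CC(C)=O | starting material
4 | ethyl (4E,8E)-2-acetyl-5,9,13-trimethyltetradeca-4,8,12-trienoate (racemic at C2) | CCOC(=O)C(C/C=C(\C)CC/C=C(\C)CCC=C(C)C)C(C)=O | intermediate (not isolated)
5 | (5E,9E)-6,10,14-trimethylpentadeca-5,9,13-trien-2-one | CC(=O)CC/C=C(\C)CC/C=C(\C)CCC=C(C)C | intermediate
6 | (5E,9E,13E)-15-hydroxy-6,10,14-trimethylpentadeca-5,9,13-trien-2-one | CC(=O)CC/C=C(\C)CC/C=C(\C)CC/C=C(\C)CO | intermediate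
7 | (5E,9E,13S,14S)-13,14-epoxy-15-hydroxy-6,10,14-trimethylpentadeca-5,9-dien-2-one | CC(=O)CC/C=C(\C)CC/C=C(\C)CC[C@@H]1O[C@@]1(C)CO | intermediate
8 | (5E,9E,13S,14S)-15-(tert-butyldimethylsilyloxy)-13,14-epoxy-6,10,14-trimethylpentadeca-5,9-dien-2-one | CC(=O)CC/C=C(\C)CC/C=C(\C)CC[C@@H]1O[C@@]1(C)CO[Si](C)(C)C(C)(C)C | intermediate
9 | 18-(tert-butyldimethylsilyloxy)-8α,13-epoxy-14,15-dinorlabd-12-en-3β-ol | CC1=CC[C@@H]2[C@@]3(C)CC[C@H](O)[C@@](C)(CO[Si](C)(C)C(C)(C)C)[C@@H]3CC[C@@]2(C)O1 | intermediate
10 | O-[18-(tert-butyldimethylsilyloxy)-8α,13-epoxy-14,15-dinorlabd-12-en-3β-yl] 1H-imidazole-1-carbothioate | CC1=CC[C@@H]2[C@@]3(C)CC[C@H](OC(=S)n4ccnc4)[C@@](C)(CO[Si](C)(C)C(C)(C)C)[C@@H]3CC[C@@]2(C)O1 | intermediate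
11 | 18-(tert-butyldimethylsilyloxy)-8α,13-epoxy-14,15-dinorlabd-12-ene | CC1=CC[C@@H]2[C@@]3(C)CCC[C@@](C)(CO[Si](C)(C)C(C)(C)C)[C@@H]3CC[C@@]2(C)O1 | intermediate
12 | (13S)-13-methoxy-8α,13-epoxy-14,15-dinorlabdan-18-ol (13β-methoxy, axial) | CO[C@]1(C)CC[C@@H]2[C@@]3(C)CCC[C@@](C)(CO)[C@@H]3CC[C@@]2(C)O1 | intermediate
13 | (13S)-13-methoxy-6α,18:8α,13-diepoxy-14,15-dinorlabdane | CO[C@]1(C)CC[C@@H]2[C@@]3(C)CCC[C@@](C)(CO4)[C@@H]3[C@@H]4C[C@@]2(C)O1 | intermediate
14 | (13S)-13-methoxy-8α,13-epoxy-14,15-dinorlabdan-18,6α-olide | CO[C@]1(C)CC[C@@H]2[C@@]3(C)CCC[C@@](C)(C(=O)O4)[C@@H]3[C@@H]4C[C@@]2(C)O1 | intermediate (not isolated)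
15 | 8α-hydroxy-13-oxo-14,15-dinorlabdan-18,6α-olide | CC(=O)CC[C@@H]1[C@@]2(C)CCC[C@@](C)(C(=O)O3)[C@@H]2[C@@H]3C[C@@]1(C)O | intermediate
16 | diethyl [3-(trimethylsilyl)prop-2-yn-1-yl]phosphonate | CCOP(=O)(CC#C[Si](C)(C)C)OCC | starting material
17 | (13E)-8α-hydroxy-13-[3-(trimethylsilyl)prop-2-yn-1-ylidene]-14,15-dinorlabdan-18,6α-olide | C[Si](C)(C)C#C/C=C(\C)CC[C@@H]1[C@@]2(C)CCC[C@@](C)(C(=O)O3)[C@@H]2[C@@H]3C[C@@]1(C)O | intermediate (not isolated)
18 | (13E)-8α-hydroxy-13-(prop-2-yn-1-ylidene)-14,15-dinorlabdan-18,6α-olide | C#C/C=C(\C)CC[C@@H]1[C@@]2(C)CCC[C@@](C)(C(=O)O3)[C@@H]2[C@@H]3C[C@@]1(C)O | intermediate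
19 | (13E)-6α,8α-dihydroxy-13-(prop-2-yn-1-ylidene)-14,15-dinorlabdan-18-al | C#C/C=C(\C)CC[C@@H]1[C@@]2(C)CCC[C@@](C)(C=O)[C@@H]2[C@@H](O)C[C@@]1(C)O | intermediate
20 | but-2-ynoic acid | CC#CC(=O)O | starting material
21 | (Z)-3-iodobut-2-enoic acid | C/C(I)=C/C(=O)O | intermediate
22 | (2Z,6E)-6-(6α,8α-dihydroxy-18-oxo-14,15-dinorlabdan-13-ylidene)-3-methylhex-2-en-4-ynoic acid | C/C(C#C/C=C(\C)CC[C@@H]1[C@@]2(C)CCC[C@@](C)(C=O)[C@@H]2[C@@H](O)C[C@@]1(C)O)=C/C(=O)O | intermediate (not isolated)
23 | CNP0278517.1, (13E)-13-{2-[(2Z)-3-methyl-5-oxofuran-2(5H)-ylidene]ethylidene}-6α,8α-dihydroxy-14,15-dinorlabdan-18-al | CC1=CC(=O)O/C1=C\C=C(/C)CC[C@@H]1[C@@]2(C)CCC[C@@](C)(C=O)[C@@H]2[C@@H](O)C[C@@]1(C)O | target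

Total step count: 15. Longest linear sequence: 14 steps (steps 1–13 and 15); step 14 is a one-step side branch.

Steps most likely to fail

Step 6. The inductive pull of the silyloxymethyl group may slow ionisation of the tertiary C–O bond. Rearrangement of the epoxide to a carbonyl compound, closure at the secondary epoxide carbon, or proton loss after the first or second ring could then compete with the full cascade. The fallback sets out from 8 and closes the rings by radicals instead of cations. Cp2TiCl (trivalent titanium, made in the flask from Cp2TiCl2 and Mn dust, THF, rt) opens the epoxide homolytically at the tertiary carbon whatever the inductive effect. The carbon radical closes rings A and B through the same chair–chair fold, and the cascade ends by hydrogen loss to the exocyclic alkene of 3β-hydroxy-18-(tert-butyldimethylsilyloxy)-14,15-dinorlabd-8(17)-en-13-one F1. Catalytic p-TsOH in CH2Cl2 then protonates the 8(17)-alkene and the ketone oxygen closes ring C from the equatorial α side, which returns the route to 9.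

Step 10. The neopentyl-type O18 alkoxyl radical may fragment with loss of formaldehyde faster than it abstracts the 6α-hydrogen. The mixed ketal may also collapse to the enol ether in the iodine-containing medium and be consumed by the oxidant. The fallback sets out from 12 and directs the C–H oxidation from a carboxylate instead of an alkoxyl radical. TEMPO (cat.)/PhI(OAc)2 in MeCN/water oxidises the primary alcohol to the acid while the aqueous medium hydrolyses the ketal, giving 8α-hydroxy-13-oxo-14,15-dinorlabdan-18-oic acid F2. Carboxylate-directed iron-catalysed C–H oxidation ([Fe(PDP)(MeCN)2](SbF6)2 as the enantiomer matched to F2, H2O2, MeCN) should then lactonise at the γ-methylene C6 on the α face beside the equatorial carboxyl group. This rejoins the route at 15 and makes step 11 unnecessary.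

Step 12. The olefination may discriminate poorly between the methyl and the methylene arm of the ketone, giving a (13E)/(13Z) mixture that is hard to separate, and it may be slow while the ketone is held as its hemiketal alkoxide. The fallback sets out from 15 and builds the trisubstituted alkene by alkyne carbometalation instead of carbonyl olefination. LiN(i-Pr)2 and ClP(O)(OEt)2 convert the methyl ketone into the terminal enol phosphate, 13-(diethoxyphosphoryloxy)-8α-hydroxy-14,15-dinorlabd-13(16)-en-18,6α-olide F3 (the hindered C8 alkoxide is expected to stay free). More LiN(i-Pr)2 eliminates it to the terminal alkyne, 8α-hydroxy-14,15-dinorlabd-13(16)-yn-18,6α-olide F4. Zirconium-catalysed methylalumination (Me3Al, Cp2ZrCl2) followed by I2 gives, by syn addition, (13E)-8α-hydroxy-14-iodo-15-norlabd-13-en-18,6α-olide F5 as one geometric isomer. Sonogashira coupling with trimethylsilylacetylene (Pd(PPh3)4, CuI, Et3N) then gives 17, which fluoride converts into 18 as in step 12.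

Further compounds
F1 | step 6 | 3β-hydroxy-18-(tert-butyldimethylsilyloxy)-14,15-dinorlabd-8(17)-en-13-one | CC(=O)CC[C@@H]1[C@@]2(C)CC[C@H](O)[C@@](C)(CO[Si](C)(C)C(C)(C)C)[C@@H]2CCC1=C
F2 | step 10 | 8α-hydroxy-13-oxo-14,15-dinorlabdan-18-oic acid | CC(=O)CC[C@@H]1[C@@]2(C)CCC[C@@](C)(C(=O)O)[C@@H]2CC[C@@]1(C)O
F3 | step 12 | 13-(diethoxyphosphoryloxy)-8α-hydroxy-14,15-dinorlabd-13(16)-en-18,6α-olide | C=C(OP(=O)(OCC)OCC)CC[C@@H]1[C@@]2(C)CCC[C@@](C)(C(=O)O3)[C@@H]2[C@@H]3C[C@@]1(C)O
F4 | step 12 | 8α-hydroxy-14,15-dinorlabd-13(16)-yn-18,6α-olide | C#CCC[C@@H]1[C@@]2(C)CCC[C@@](C)(C(=O)O3)[C@@H]2[C@@H]3C[C@@]1(C)O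
F5 | step 12 | (13E)-8α-hydroxy-14-iodo-15-norlabd-13-en-18,6α-olide | I/C=C(\C)CC[C@@H]1[C@@]2(C)CCC[C@@](C)(C(=O)O3)[C@@H]2[C@@H]3C[C@@]1(C)O
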